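**Plan**

- Feature used: on the oxolane ring, C3 and C4 carry one-carbon arms (CH2O on C3, ArCH2 on C4) that are cis to each other and trans to the C2 aryl group. Joining the two arm carbons gives a cyclobutane cis-fused to the C3–C4 edge.
- Retrosynthesis: cut the ester C–O bond; rejoin the two arm carbons as an arylcyclobutene; cut its aryl–C bond back to a cyclobutanone; cut the two ring-to-arm bonds (C3–CH2 and C4–C) to a (5R)-5-aryl butenolide and allene. The butenolide comes from an acrylate by metathesis, and the carbinol from aldehyde plus vinyl.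
- Forward: the oxygen ring closes first as the butenolide, and the temporary four-membered ring is added photochemically. The lactone is then reduced to the oxolane, the second aryl ring is joined by Grignard addition, the four-membered ring is cut by ozonolysis, and acylation and hydrogenolysis finish the route.
- Stereochemistry: C2 from a Sharpless kinetic resolution; C3 and C4 from the cis-fused photocycloaddition on the face anti to the aryl group; the side-chain centre from (R)-2-methylbutanoic acid.

Key step: step 5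

Assumption: the kinetic resolution in step 2 follows the usual Sharpless sense, so that D-(−)-diisopropyl tartrate leaves the (R)-carbinol; the other tartrate would be used if the recovered alcohol proved to be (S).

**Route**

Step 1
Reactants: 1 4-(benzyloxy)-3-methoxybenzaldehyde
Product: 2 rac-1-[4-(benzyloxy)-3-methoxyphenyl]prop-2-en-1-ol
Conditions: CH2=CHMgBr, THF, −78 → 0 °C; aq. NH4Cl
Reagents that add atoms: vinylmagnesium bromide, C=C[Mg]Br
Why: Grignard 1,2-addition to a non-enolisable aromatic aldehyde gives the racemic allylic alcohol, and no stereocontrol is needed because the next step resolves it.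

Step 2
Reactants: 2 rac-1-[4-(benzyloxy)-3-methoxyphenyl]prop-2-en-1-ol
Product: 3 (R)-1-[4-(benzyloxy)-3-methoxyphenyl]prop-2-en-1-ol
Conditions: Ti(OiPr)4 (0.15 equiv), D-(−)-diisopropyl tartrate (0.2 equiv), t-BuOOH (0.6 equiv), 4 Å sieves, CH2Cl2, −20 °C; chromatography on Et3N-washed silica
Reagents that add atoms: none
Why: Sharpless kinetic resolution, in which the Ti(OiPr)4–tartrate catalyst epoxidises the (S)-alcohol much faster, so the (R)-alcohol, whose carbinol carbon becomes C2 of the target, is recovered and separated from the epoxy alcohol.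

Step 3
Reactants: 3 (R)-1-[4-(benzyloxy)-3-methoxyphenyl]prop-2-en-1-ol
Product: 4 (R)-1-[4-(benzyloxy)-3-methoxyphenyl]prop-2-en-1-yl prop-2-enoate
Conditions: acryloyl chloride, Et3N, CH2Cl2, −20 → 0 °C
Reagents that add atoms: acryloyl chloride, C=CC(=O)Cl
Why: O-acylation of the secondary alcohol with an acid chloride under mild base installs the acrylate without touching the carbinol centre, and basic conditions avoid ionisation of the electron-rich allylic ester.

Step 4
Reactants: 4 (R)-1-[4-(benzyloxy)-3-methoxyphenyl]prop-2-en-1-yl prop-2-enoate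
Product: 5 (5R)-5-[4-(benzyloxy)-3-methoxyphenyl]furan-2(5H)-one
Conditions: second-generation Grubbs catalyst RuCl2(=CHPh)(H2IMes)(PCy3) (5 mol%), CH2Cl2 (0.01 M), reflux
Reagents that add atoms: none
Why: Ring-closing olefin metathesis of the allyl acrylate closes the unsaturated five-membered lactone with loss of ethylene under neutral conditions, which leave the acidic benzylic γ-hydrogen and hence the stereocentre alone.

Step 5
Reactants: 5 (5R)-5-[4-(benzyloxy)-3-methoxyphenyl]furan-2(5H)-one; 6 propadiene (allene)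
Product: 7 (1R,4R,5R)-4-[4-(benzyloxy)-3-methoxyphenyl]-7-methylidene-3-oxabicyclo[3.2.0]heptan-2-one
Conditions: allene (ca. 10 equiv, condensed), acetone, hν (medium-pressure Hg lamp, Pyrex filter), −78 °C
Reagents that add atoms: none
Why: Acetone-sensitised excitation gives the triplet butenolide, which adds to allene stepwise through a triplet 1,4-biradical that closes after spin inversion, the course of the well-known enone–allene [2+2] photocycloaddition. The only ring closed is the temporary four-membered ring, formed by radical recombination across the former C3=C4 bond of the furanone, and its fusion to the five-membered lactone can only be cis. The two new stereocentres (C1 and C5 of the adduct) are set by the existing aryl-bearing centre, because allene approaches the flat butenolide on the face opposite the aryl group. The step needs head-to-head regiochemistry, with the central allene carbon on the lactone α-carbon and a terminal CH2 on the β-carbon, which is the normal orientation of allene towards enones and enoates. It also needs the lactone and not the arene to be excited, which the Pyrex cut-off with acetone as sensitiser should secure, while excess allene at low temperature keeps capture faster than unimolecular decay.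

Step 6
Reactants: 7 (1R,4R,5R)-4-[4-(benzyloxy)-3-methoxyphenyl]-7-methylidene-3-oxabicyclo[3.2.0]heptan-2-one
Product: 8 (1R,4R,5R)-4-[4-(benzyloxy)-3-methoxyphenyl]-7-methylidene-3-oxabicyclo[3.2.0]heptan-2-ol (anomeric mixture)
Conditions: i-Bu2AlH (1.1 equiv), CH2Cl2, −78 °C; aq. potassium sodium tartrate
Reagents that add atoms: none
Why: Partial reduction of a γ-lactone by i-Bu2AlH at low temperature stops at the aluminium hemiacetal, which gives the lactol on work-up, while the alkene, the benzyl ether and the stereocentres are inert.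

Step 7
Reactants: 8 (1R,4R,5R)-4-[4-(benzyloxy)-3-methoxyphenyl]-7-methylidene-3-oxabicyclo[3.2.0]heptan-2-ol
Product: 9 (1R,2R,5R)-2-[4-(benzyloxy)-3-methoxyphenyl]-6-methylidene-3-oxabicyclo[3.2.0]heptane
Conditions: Et3SiH (3 equiv), BF3·OEt2 (1.5 equiv), CH2Cl2, −78 → −40 °C; aq. NaHCO3
Reagents that add atoms: none
Why: Ionic hydrogenation, in which BF3·OEt2 ionises the lactol to the oxocarbenium ion and Et3SiH reduces it to the cyclic ether, while at this temperature the benzylic C–O bond of the ring should not ionise.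

Step 8
Reactants: 9 (1R,2R,5R)-2-[4-(benzyloxy)-3-methoxyphenyl]-6-methylidene-3-oxabicyclo[3.2.0]heptane
Product: 10 (1R,2R,5S)-2-[4-(benzyloxy)-3-methoxyphenyl]-3-oxabicyclo[3.2.0]heptan-6-one
Conditions: O3 (to first excess), CH2Cl2, −78 °C; Me2S, −78 °C → rt
Reagents that add atoms: ozone, [O-][O+]=O
Why: Ozonolysis of the exocyclic 1,1-disubstituted alkene with reductive work-up gives the cyclobutanone, since the alkene reacts far faster than the arenes and the ring-fusion carbon next to the ketone cannot epimerise because the fusion must stay cis.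

Step 9
Reactants: 10 (1R,2R,5S)-2-[4-(benzyloxy)-3-methoxyphenyl]-3-oxabicyclo[3.2.0]heptan-6-one; 11 1-(benzyloxy)-4-bromo-2-methoxybenzene
Product: 13 (1R,2R,5S,6S)-2,6-bis[4-(benzyloxy)-3-methoxyphenyl]-3-oxabicyclo[3.2.0]heptan-6-ol, via arylmagnesium bromide 12 (not isolated)
Conditions: 11, Mg, I2 (cat.), THF, reflux; then 10, THF, −78 → 0 °C; aq. NH4Cl
Reagents that add atoms: none
Why: Grignard addition of the aryl nucleophile to the strained, electrophilic cyclobutanone from its convex face should give the tertiary benzylic alcohol, whose new carbinol centre is lost in the next step.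

Step 10
Reactants: 13 (1R,2R,5S,6S)-2,6-bis[4-(benzyloxy)-3-methoxyphenyl]-3-oxabicyclo[3.2.0]heptan-6-ol
Product: 14 (1R,2R,5R)-2,6-bis[4-(benzyloxy)-3-methoxyphenyl]-3-oxabicyclo[3.2.0]hept-6-ene
Conditions: Burgess reagent (methyl N-(triethylammoniumsulfonyl)carbamate, 1.5 equiv), THF, 50 °C
Reagents that add atoms: none
Why: Burgess dehydration by syn elimination through the sulfamate ester should give the 1-arylcyclobutene, because the only β-hydrogen cis to the concave-face oxygen sits on the ring CH2 and a double bond to the ring-fusion carbon would be far more strained.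

Step 11
Reactants: 14 (1R,2R,5R)-2,6-bis[4-(benzyloxy)-3-methoxyphenyl]-3-oxabicyclo[3.2.0]hept-6-ene
Product: 16 {(2R,3S,4S)-2-[4-(benzyloxy)-3-methoxyphenyl]-4-{[4-(benzyloxy)-3-methoxyphenyl](hydroxy)methyl}oxolan-3-yl}methanol as a mixture of carbinol epimers, via keto aldehyde 15 (not isolated)
Conditions: O3 (to first excess), CH2Cl2/MeOH 5:1, −78 °C; Me2S, −78 → 0 °C; then NaBH4, 0 °C
Reagents that add atoms: ozone, [O-][O+]=O
Why: Ozonolysis of the strained styrene-type double bond cuts the bond between the two arm carbons, and borohydride reduction of the ketone and aldehyde in the same flask should give the diol before the ring carbons next to the carbonyl groups can epimerise; the new carbinol centre forms unselectively and is removed in step 14.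

Step 12
Reactants: 16 {(2R,3S,4S)-2-[4-(benzyloxy)-3-methoxyphenyl]-4-{[4-(benzyloxy)-3-methoxyphenyl](hydroxy)methyl}oxolan-3-yl}methanol; 17 (R)-2-methylbutanoic acid
Product: 18 {(2R,3S,4S)-2-[4-(benzyloxy)-3-methoxyphenyl]-4-{[4-(benzyloxy)-3-methoxyphenyl](hydroxy)methyl}oxolan-3-yl}methyl (2R)-2-methylbutanoate
Conditions: 17 (1.05 equiv), DCC (1.1 equiv), DMAP (0.1 equiv), CH2Cl2, −20 → 0 °C
Reagents that add atoms: none
Why: Steglich esterification acylates the primary alcohol much faster than the hindered secondary benzylic alcohol, and carbodiimide activation with a little DMAP at low temperature should not racemise the α-centre of the acid.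

Step 13
Reactants: 18 {(2R,3S,4S)-2-[4-(benzyloxy)-3-methoxyphenyl]-4-{[4-(benzyloxy)-3-methoxyphenyl](hydroxy)methyl}oxolan-3-yl}methyl (2R)-2-methylbutanoate
Product: 19 {(2R,3S,4S)-4-{(acetyloxy)[4-(benzyloxy)-3-methoxyphenyl]methyl}-2-[4-(benzyloxy)-3-methoxyphenyl]oxolan-3-yl}methyl (2R)-2-methylbutanoate
Conditions: Ac2O, pyridine, DMAP (cat.), CH2Cl2, 0 °C → rt
Reagents that add atoms: acetic anhydride, CC(=O)OC(C)=O
Why: DMAP-catalysed acetylation turns the benzylic hydroxyl into an acetate, a far better leaving group for hydrogenolysis than the ring ether oxygen.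

Step 14
Reactants: 19 {(2R,3S,4S)-4-{(acetyloxy)[4-(benzyloxy)-3-methoxyphenyl]methyl}-2-[4-(benzyloxy)-3-methoxyphenyl]oxolan-3-yl}methyl (2R)-2-methylbutanoate
Product: 20 {(2R,3S,4S)-2-(4-hydroxy-3-methoxyphenyl)-4-[(4-hydroxy-3-methoxyphenyl)methyl]oxolan-3-yl}methyl (2R)-2-methylbutanoate
Conditions: H2 (1 atm), 10% Pd/C, EtOAc, rt, stopped at full conversion
Reagents that add atoms: none
Why: Catalytic hydrogenolysis over Pd/C cleaves the two aryl benzyl ethers and the activated benzylic C–OAc bond, whereas the benzylic C–O bond of the oxolane, a poorer leaving group held in a ring, should react much more slowly under neutral conditions.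

**Compound list**

1 | 4-(benzyloxy)-3-methoxybenzaldehyde (O-benzylvanillin) | COc1cc(C=O)ccc1OCc1ccccc1 | starting material
2 | rac-1-[4-(benzyloxy)-3-methoxyphenyl]prop-2-en-1-ol | C=CC(O)c1ccc(OCc2ccccc2)c(OC)c1 | intermediate
3 | (R)-1-[4-(benzyloxy)-3-methoxyphenyl]prop-2-en-1-ol | C=C[C@@H](O)c1ccc(OCc2ccccc2)c(OC)c1 | intermediate
4 | (R)-1-[4-(benzyloxy)-3-methoxyphenyl]prop-2-en-1-yl prop-2-enoate | C=CC(=O)O[C@H](C=C)c1ccc(OCc2ccccc2)c(OC)c1 | intermediate
5 | (5R)-5-[4-(benzyloxy)-3-methoxyphenyl]furan-2(5H)-one | C1=CC(=O)O[C@H]1c1ccc(OCc2ccccc2)c(OC)c1 | intermediate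
6 | propadiene (allene) | C=C=C | starting material
7 | (1R,4R,5R)-4-[4-(benzyloxy)-3-methoxyphenyl]-7-methylidene-3-oxabicyclo[3.2.0]heptan-2-one (cis-fused, four-membered ring anti to the aryl group) | [C@@H]12CC(=C)[C@@H]1C(=O)O[C@H]2c1ccc(OCc2ccccc2)c(OC)c1 | intermediate
8 | (1R,4R,5R)-4-[4-(benzyloxy)-3-methoxyphenyl]-7-methylidene-3-oxabicyclo[3.2.0]heptan-2-ol (lactol, both anomers) | [C@@H]12CC(=C)[C@@H]1C(O)O[C@H]2c1ccc(OCc2ccccc2)c(OC)c1 | intermediate
9 | (1R,2R,5R)-2-[4-(benzyloxy)-3-methoxyphenyl]-6-methylidene-3-oxabicyclo[3.2.0]heptane | [C@@H]12CC(=C)[C@@H]1CO[C@H]2c1ccc(OCc2ccccc2)c(OC)c1 | intermediate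
10 | (1R,2R,5S)-2-[4-(benzyloxy)-3-methoxyphenyl]-3-oxabicyclo[3.2.0]heptan-6-one | [C@@H]12CC(=O)[C@@H]1CO[C@H]2c1ccc(OCc2ccccc2)c(OC)c1 | intermediate
11 | 1-(benzyloxy)-4-bromo-2-methoxybenzene | COc1cc(Br)ccc1OCc1ccccc1 | starting material
12 | [4-(benzyloxy)-3-methoxyphenyl]magnesium bromide | COc1cc([Mg]Br)ccc1OCc1ccccc1 | intermediate
13 | (1R,2R,5S,6S)-2,6-bis[4-(benzyloxy)-3-methoxyphenyl]-3-oxabicyclo[3.2.0]heptan-6-ol (6-aryl group on the convex face) | [C@@H]12C[C@@](O)(c3ccc(OCc4ccccc4)c(OC)c3)[C@@H]1CO[C@H]2c1ccc(OCc2ccccc2)c(OC)c1 | intermediate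
14 | (1R,2R,5R)-2,6-bis[4-(benzyloxy)-3-methoxyphenyl]-3-oxabicyclo[3.2.0]hept-6-ene | [C@@H]12C=C(c3ccc(OCc4ccccc4)c(OC)c3)[C@@H]1CO[C@H]2c1ccc(OCc2ccccc2)c(OC)c1 | intermediate
15 | (2R,3R,4S)-4-[4-(benzyloxy)-3-methoxybenzoyl]-2-[4-(benzyloxy)-3-methoxyphenyl]oxolane-3-carbaldehyde | O=C[C@@H]1[C@H](C(=O)c2ccc(OCc3ccccc3)c(OC)c2)CO[C@H]1c1ccc(OCc2ccccc2)c(OC)c1 | intermediate
16 | {(2R,3S,4S)-2-[4-(benzyloxy)-3-methoxyphenyl]-4-{[4-(benzyloxy)-3-methoxyphenyl](hydroxy)methyl}oxolan-3-yl}methanol (carbinol epimers) | OC[C@@H]1[C@H](C(O)c2ccc(OCc3ccccc3)c(OC)c2)CO[C@H]1c1ccc(OCc2ccccc2)c(OC)c1 | intermediate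
17 | (R)-2-methylbutanoic acid | CC[C@@H](C)C(=O)O | starting material
18 | {(2R,3S,4S)-2-[4-(benzyloxy)-3-methoxyphenyl]-4-{[4-(benzyloxy)-3-methoxyphenyl](hydroxy)methyl}oxolan-3-yl}methyl (2R)-2-methylbutanoate | CC[C@@H](C)C(=O)OC[C@@H]1[C@H](C(O)c2ccc(OCc3ccccc3)c(OC)c2)CO[C@H]1c1ccc(OCc2ccccc2)c(OC)c1 | intermediate
19 | {(2R,3S,4S)-4-{(acetyloxy)[4-(benzyloxy)-3-methoxyphenyl]methyl}-2-[4-(benzyloxy)-3-methoxyphenyl]oxolan-3-yl}methyl (2R)-2-methylbutanoate | CC[C@@H](C)C(=O)OC[C@@H]1[C@H](C(OC(C)=O)c2ccc(OCc3ccccc3)c(OC)c2)CO[C@H]1c1ccc(OCc2ccccc2)c(OC)c1 | intermediate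
20 | {(2R,3S,4S)-2-(4-hydroxy-3-methoxyphenyl)-4-[(4-hydroxy-3-methoxyphenyl)methyl]oxolan-3-yl}methyl (2R)-2-methylbutanoate | CC[C@@H](C)C(=O)OC[C@@H]1[C@H](Cc2ccc(O)c(OC)c2)CO[C@H]1c1ccc(O)c(OC)c1 | target

**Summary**

Total step count: 14. Longest linear sequence: 14 steps, from 1 to 20; allene 6, bromide 11 and acid 17 are used as purchased.

**Steps most likely to fail**

Step 5. The excited 5-aryl butenolide may decay by other paths (aryl migration, or quenching by the electron-rich arene) before allene captures it. The addition may also show incomplete facial or head-to-head control, and exchange of the acidic γ-hydrogen of 5 would erode its enantiomeric purity. The fallback builds the same cyclobutanone by a thermal ketene cycloaddition and sets out from alcohol 3. O-allylation (NaH, allyl bromide, THF) gives 1-(benzyloxy)-2-methoxy-4-[(1R)-1-(prop-2-en-1-yloxy)prop-2-en-1-yl]benzene F1. Ring-closing metathesis with the second-generation Grubbs catalyst gives (2R)-2-[4-(benzyloxy)-3-methoxyphenyl]-2,5-dihydrofuran F2. Dichloroketene, generated from Cl3CCOCl with Zn–Cu couple in Et2O, should add to the ring alkene on the face opposite the aryl group, with the carbonyl carbon expected on the less hindered olefinic carbon remote from the aryl-bearing centre. This gives cis-fused 2-[4-(benzyloxy)-3-methoxyphenyl]-7,7-dichloro-3-oxabicyclo[3.2.0]heptan-6-one F3; a regioisomer, if formed, would be separated here. Zn in AcOH removes both chlorines and the route is rejoined at cyclobutanone 10.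

Step 11. Once the alkene is consumed, ozone may attack the two electron-rich arenes or the benzylic ether positions, and the keto aldehyde may epimerise at the ring carbons next to its carbonyl groups before it is reduced. The fallback replaces ozone by a two-stage glycol cleavage and sets out from cyclobutene 14. OsO4 (cat.) with N-methylmorpholine N-oxide in acetone–water should dihydroxylate the convex face to give cis-2,6-bis[4-(benzyloxy)-3-methoxyphenyl]-3-oxabicyclo[3.2.0]heptane-6,7-diol F4, with both hydroxyls on the convex face. NaIO4 in buffered THF–water cleaves the glycol to keto aldehyde 15, which is reduced at once with NaBH4 to diol 16.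

Step 14. Hydrogenolysis may go too far and open the oxolane at its benzylic C2–O bond once the phenols are free, or the benzylic acetate may be cleaved incompletely. The fallback removes the benzylic oxygen by radical chemistry and sets out from alcohol 18. 1,1'-Thiocarbonyldiimidazole with DMAP in THF gives the O-{[4-(benzyloxy)-3-methoxyphenyl][oxolan-3-yl]methyl} 1H-imidazole-1-carbothioate of 18, F5. Barton–McCombie reduction (Bu3SnH, AIBN, toluene, 80 °C) gives {(2R,3S,4S)-2-[4-(benzyloxy)-3-methoxyphenyl]-4-{[4-(benzyloxy)-3-methoxyphenyl]methyl}oxolan-3-yl}methyl (2R)-2-methylbutanoate F6. A short hydrogenolysis (H2, Pd/C, EtOAc), now limited to the two fast-reacting aryl benzyl ethers, then gives target 20.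

**Further compounds**

F1 | step 5 | 1-(benzyloxy)-2-methoxy-4-[(1R)-1-(prop-2-en-1-yloxy)prop-2-en-1-yl]benzene | C=CCO[C@H](C=C)c1ccc(OCc2ccccc2)c(OC)c1
F2 | step 5 | (2R)-2-[4-(benzyloxy)-3-methoxyphenyl]-2,5-dihydrofuran | C1=CCO[C@H]1c1ccc(OCc2ccccc2)c(OC)c1
F3 | step 5 | cis-fused 2-[4-(benzyloxy)-3-methoxyphenyl]-7,7-dichloro-3-oxabicyclo[3.2.0]heptan-6-one, four-membered ring anti to the aryl group | [C@@H]12C(Cl)(Cl)C(=O)[C@@H]1CO[C@H]2c1ccc(OCc2ccccc2)c(OC)c1
F4 | step 11 | cis-2,6-bis[4-(benzyloxy)-3-methoxyphenyl]-3-oxabicyclo[3.2.0]heptane-6,7-diol, hydroxyls on the convex face | [C@@H]12[C@@H](O)[C@](O)(c3ccc(OCc4ccccc4)c(OC)c3)[C@@H]1CO[C@H]2c1ccc(OCc2ccccc2)c(OC)c1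
F5 | step 14 | {(2R,3S,4S)-2-[4-(benzyloxy)-3-methoxyphenyl]-4-{[4-(benzyloxy)-3-methoxyphenyl][(1H-imidazole-1-carbothioyl)oxy]methyl}oxolan-3-yl}methyl (2R)-2-methylbutanoate | CC[C@@H](C)C(=O)OC[C@@H]1[C@H](C(OC(=S)n2ccnc2)c2ccc(OCc3ccccc3)c(OC)c2)CO[C@H]1c1ccc(OCc2ccccc2)c(OC)c1
F6 | step 14 | {(2R,3S,4S)-2-[4-(benzyloxy)-3-methoxyphenyl]-4-{[4-(benzyloxy)-3-methoxyphenyl]methyl}oxolan-3-yl}methyl (2R)-2-methylbutanoate | CC[C@@H](C)C(=O)OC[C@@H]1[C@H](Cc2ccc(OCc3ccccc3)c(OC)c2)CO[C@H]1c1ccc(OCc2ccccc2)c(OC)c1
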